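D in west and south, as read through a scatter of 1 percentage point, starts straight and then flattens, so we read each curve at its two ends and join them.

| flask | Z | J | remark | time |
|---|---|---|---|---|
| west | 0.45 M | 0.30 equiv | run made earlier |  |
| south | 0.15 M | 0.30 equiv | run made earlier |  |
| cedar | 0.30 M | 0.300 equiv |  | 40 h |
| elm | 0.30 M | 0.400 equiv |  | 40 h |
| larch | 0.30 M | 0.600 equiv |  | 40 h |
| oak | 0.30 M | 1.00 equiv |  | 40 h |
| maple | 0.30 M | 1.50 equiv |  | 40 h |

| run | time / h | D / % |
|---|---|---|
| west | 1.33 | 2.0 |
| west | 4.00 | 6.1 |
| west | 6.00 | 8.0 |
| west | 10.0 | 7.5 |
| west | 15.0 | 11.4 |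
| west | 20.0 | 15.9 |
| west | 25.0 | 16.2 |
| south | 3.00 | 1.2 |
| south | 6.00 | 4.6 |
| south | 10.0 | 3.5 |
| south | 15.0 | 4.7 |
| south | 20.0 | 7.4 |
| south | 25.0 | 8.1 |

(each reading ± 1 percentage point)

- "hardly changes" means that all values lie within two and a half points (for a concentration: within two and a half percent of the largest)

- amount of D at the end, in percent of the Z charged for cedar, elm, larch, oak, maple, in this order
- the shape of the row from first to last (hardly changes / falls, then rises / rises, then falls / rises all the way / falls all the way)

At the start, the readings at 4.00 h and 6.00 h give west a slope of 0.0141 h⁻¹ of the charged Z. Those at 3.00 h and 6.00 h give south 0.00644 h⁻¹. At the end, the last two readings of each run lie within the scatter of each other, so we take their mean as a level: 16.1 % for west and 7.75 % for south. Level over slope gives 11.4 h for west and 12.0 h for south. These are close, although west holds 3.00 times the Z of south. So we carry their mean, 11.7 h, a reading with the scatter of its runs, as the knee time: the time at which the straight start would reach the level, which is the time constant of a first-order rise.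

Joined, we let D rise as the level times one minus the exponential of minus time over knee time. Cedar's charge of J, 0.0900 M, is the mean of the charges of west and south, so we give cedar their mean slope, 0.0103 h⁻¹. We assume that the slope follows J and that the knee time stays, though both runs used the same equivalents. The asked 40 h is 3.42 knee times, so we reckon the end of cedar at 11.6 %. For maple, with 5.00 times the J, we reckon 58.1 %.

The forecast gives 18 %, 23 %, 33 %, 50 % and 67 %, shape rises all the way; in its words the rise with concentration “suggests a bimolecular step”. Our two ends lie lower than its values.

The flasks end at 13.8 %, 17.9 %, 25.3 %, 37.8 % and 49.4 %, shape rises all the way. Cedar stands above our end and maple below it.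

    Z + J ⇌ D (K = 15.0 M⁻¹, k = 0.120 M⁻¹ h⁻¹)
    2 Z → X (k = 3.10 × 10⁻⁵ M⁻¹ h⁻¹)
    Z → E (k = 0.0270 h⁻¹)

In cedar, the forward passing of Z into E runs 2.5 times as fast as the forward passing of Z + J into D at the start and 4.6 times as fast at 40.0 h, when E stands at 58.9 % against D at 13.8 %. The knee time puts 84.7 % of the end D in place at half of the time; cedar shows 80.9 % and maple 88.6 %.

The numbers in the tables are calculated with made-up constants, noise included.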